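**Retrosynthetic overview**
1. The target is two (2S)-flavanones joined by a diaryl ether from C4' of ring B of unit 1 to C6 of ring A of unit 2. The last operations are hydrogenolysis of five benzyl ethers and oxidation of a C4 methyl ether to the ring-C ketone of unit 1.
2. Key disconnection, ring C of unit 1: O1–C8a–C4a–C4 is a salicylaldehyde-derived 4-methoxy ortho-quinone methide (heterodiene) and C2–C3 is the vinyl group of a styrene. O1–C2 and C3–C4 are therefore made in one enantioselective inverse-demand oxa-[4+2] reaction on a styrene that already carries unit 2.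
3. That styrene comes from base-free Stille vinylation of an aryl bromide. Its (2S)-flavanone stereocentre is set beforehand by asymmetric conjugate addition of the ring-B arylboronic acid to a chromone.
4. The chromone is built from 2-hydroxy-4,6-bis(benzyloxy)acetophenone by Elbs para-hydroxylation (C6–O), O-arylation with a diaryliodonium salt (diaryl ether) and enaminone cyclisation.
5. Ring order: ring C of unit 2 (step 4, stereocentre in step 5), then ring C of unit 1 (step 7).

Key step: step 7

Remark: the sense of induction of the chiral catalyst in step 5 is assigned by analogy and is to be confirmed on a model substrate; the antipodal catalyst is used if it proves opposite. In step 7 the catalyst enantiomer that delivers the drawn adduct is to be established on a model substrate.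
Remark: the key step is drawn as giving the 2,4-cis adduct 15; any C4 epimer has the same C2 configuration and converges in step 8.

**Step 1**
Reactants: 1 2,4,6-trihydroxybenzaldehyde
Product: 2 2-hydroxy-4,6-bis(benzyloxy)benzaldehyde
Conditions: BnBr (2.05 equiv), K2CO3, DMF, 0 °C to rt
Reagents that add atoms: benzyl bromide, BrCc1ccccc1
Why: Williamson etherification in which the 4-OH and one ortho OH are alkylated while the last ortho OH stays locked in the hydrogen bond to the formyl group and resists benzylation at room temperature.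

**Step 2**
Reactants: 3 1-[2-hydroxy-4,6-bis(benzyloxy)phenyl]ethan-1-one
Product: 5 1-[3,6-dihydroxy-2,4-bis(benzyloxy)phenyl]ethan-1-one, via aryl sulfate 4 (not isolated)
Conditions: K2S2O8, KOH aq, pyridine, 0 °C to rt; then HCl aq, 80 °C, Ar
Reagents that add atoms: potassium peroxodisulfate, [K+].[K+].[O-]S(=O)(=O)OOS(=O)(=O)[O-]
Why: Elbs persulfate oxidation, in which the phenoxide attacks a peroxide oxygen through the free carbon para to the chelated OH (the position between the two benzyloxy groups) and acid then hydrolyses the aryl sulfate, as in the classical route to 2,5-dihydroxy-4,6-dialkoxyacetophenones.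

**Step 3**
Reactants: 5 1-[3,6-dihydroxy-2,4-bis(benzyloxy)phenyl]ethan-1-one; 6 bis(4-bromophenyl)iodonium triflate
Product: 7 1-[3-(4-bromophenoxy)-6-hydroxy-2,4-bis(benzyloxy)phenyl]ethan-1-one
Conditions: K2CO3 (1.2 equiv), MeCN, rt to 40 °C, Ar, dark
Reagents that add atoms: none
Why: Metal-free O-arylation of a phenoxide with a diaryliodonium salt (ligand coupling at trivalent iodine), which tolerates two ortho substituents, while the 6-OH stays locked in the hydrogen bond to the acetyl group, the same discrimination that lets 2,5-dihydroxyacetophenones be alkylated at the 5-oxygen only.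

**Step 4**
Reactants: 7 1-[3-(4-bromophenoxy)-6-hydroxy-2,4-bis(benzyloxy)phenyl]ethan-1-one
Product: 9 5,7-bis(benzyloxy)-6-(4-bromophenoxy)-4H-chromen-4-one, via enaminone 8 (not isolated)
Conditions: Me2NCH(OMe)2, toluene, 95 °C; then HCl aq, CH2Cl2, 40 °C
Reagents that add atoms: N,N-dimethylformamide dimethyl acetal, COC(OC)N(C)C
Why: Standard enaminone chromone synthesis, in which the methyl ketone condenses with the amide acetal and acid then drives conjugate addition of the phenol and loss of dimethylamine, closing ring C of unit 2.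

**Step 5**
Reactants: 9 5,7-bis(benzyloxy)-6-(4-bromophenoxy)-4H-chromen-4-one; 10 [4-(benzyloxy)phenyl]boronic acid
Product: 11 (2S)-5,7-bis(benzyloxy)-2-[4-(benzyloxy)phenyl]-6-(4-bromophenoxy)chroman-4-one
Conditions: Pd(OCOCF3)2 (5 mol%), (R)-t-BuPyOx (6 mol%), NH4PF6, H2O (5 equiv), ClCH2CH2Cl, 60 °C, air
Reagents that add atoms: none
Why: Palladium-catalysed asymmetric conjugate addition of an arylboronic acid to a chromone, in which the aryl group on cationic divalent palladium inserts the C2=C3 bond on the face left open by the tert-butyl group of the pyridine-oxazoline ligand (C2 set as S with the R ligand, by analogy with cyclic enones) and water protonates the palladium enolate, all without base, so the flavanone cannot racemise by ring opening and the aryl bromide is not touched.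

**Step 6**
Reactants: 11 (2S)-5,7-bis(benzyloxy)-2-[4-(benzyloxy)phenyl]-6-(4-bromophenoxy)chroman-4-one
Product: 12 (2S)-5,7-bis(benzyloxy)-2-[4-(benzyloxy)phenyl]-6-(4-ethenylphenoxy)chroman-4-one
Conditions: Bu3SnCH=CH2, Pd(PPh3)4 (5 mol%), toluene, 100 °C; KF aq work-up
Reagents that add atoms: tributyl(vinyl)stannane, C=C[Sn](CCCC)(CCCC)CCCC
Why: Migita–Kosugi–Stille coupling of the aryl bromide, chosen because it runs without base and so leaves the C2 stereocentre of the flavanone (prone to base-induced opening to the chalcone) and the benzyl ethers untouched.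

**Step 7**
Reactants: 2 2-hydroxy-4,6-bis(benzyloxy)benzaldehyde; 12 (2S)-5,7-bis(benzyloxy)-2-[4-(benzyloxy)phenyl]-6-(4-ethenylphenoxy)chroman-4-one
Product: 15 (2S)-5,7-bis(benzyloxy)-2-[4-(benzyloxy)phenyl]-6-{4-[(2S,4S)-5,7-bis(benzyloxy)-4-methoxychroman-2-yl]phenoxy}chroman-4-one, via dimethyl acetal 13 (not isolated), via methoxy ortho-quinone methide 14 (not isolated)
Conditions: HC(OMe)3 (3 equiv), the appropriate enantiomer of 3,3'-bis(2,4,6-triisopropylphenyl)-1,1'-binaphthyl-2,2'-diyl N-triflylphosphoramide (10 mol%), 5 Å MS, toluene/CH2Cl2, −40 to 0 °C, 2 (1.5 equiv) added slowly; Et3N quench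
Reagents that add atoms: trimethyl orthoformate, COC(OC)OC
Why: Proposed new method: the acid converts aldehyde 2 and the orthoformate into acetal 13 and ionises it to the phenol-stabilised methoxycarbenium ion (the O-protonated form of quinone methide 14), held as a hydrogen-bonded ion pair with the chiral phosphoramide anion; the terminal carbon of the vinyl group of 12 bonds to this carbon (C3–C4) and the benzylic cation developing at C2, stabilised by the para aryloxy group, is captured by the phenol oxygen (O1–C2), concertedly or in two fast steps. The closest known reactions are the achiral-acid three-component condensation of salicylaldehydes, orthoformates and styrenes to 4-methoxyflavans and chiral phosphoric-acid-catalysed [4+2] cycloadditions of ortho-quinone methides with electron-rich alkenes; new here is the union of an alkoxy quinone methide, a plain styrene and control by the counter-anion. Ring C of unit 1 closes as an inverse-demand oxa-[4+2] cycloaddition (in the stepwise limit, a six-membered oxa-cyclisation of the phenol onto the benzylic cation). C2 is set by the styrene face that the anion leaves open while the phenolic OH is anchored to its P=O group (aryl endo, hence the 2,4-cis adduct); C4 is set relative to it and is erased in step 8, and the remote stereocentre of 12 should not interfere. The step needs regioselectivity (CH2 to C4, oxygen to the benzylic carbon, secured by the polarisation of the styrene), chemoselectivity for the vinyl group over the nucleophilic C8–H positions and over self-condensation of 13 (secured by low temperature, slow addition of 2 and the bulky anion), and survival of the C4 ketone of 12, whose ketalisation is disfavoured by the flanking 5-benzyloxy group and reverses on work-up.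

**Step 8**
Reactants: 15 (2S)-5,7-bis(benzyloxy)-2-[4-(benzyloxy)phenyl]-6-{4-[(2S,4S)-5,7-bis(benzyloxy)-4-methoxychroman-2-yl]phenoxy}chroman-4-one
Product: 16 (2S)-5,7-bis(benzyloxy)-2-[4-(benzyloxy)phenyl]-6-{4-[(2S)-5,7-bis(benzyloxy)-4-oxochroman-2-yl]phenoxy}chroman-4-one
Conditions: DDQ (1.5 equiv), CH2Cl2/pH 7 buffer (10:1), 0 °C to rt
Reagents that add atoms: water, O
Why: Oxidative cleavage of an electron-rich benzylic ether by DDQ (the reaction type used to remove p-methoxybenzyl ethers): hydride is taken from C4–H, which is activated by the 5,7-dibenzyloxy ring and the methoxy group and is pseudo-axial in the 2,4-cis adduct, water adds to the oxocarbenium ion and methanol is lost, leaving the ketone without touching C2.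

**Step 9**
Reactants: 16 (2S)-5,7-bis(benzyloxy)-2-[4-(benzyloxy)phenyl]-6-{4-[(2S)-5,7-bis(benzyloxy)-4-oxochroman-2-yl]phenoxy}chroman-4-one
Product: 17 (2S)-5,7-dihydroxy-2-(4-hydroxyphenyl)-6-{4-[(2S)-5,7-dihydroxy-4-oxochroman-2-yl]phenoxy}chroman-4-one
Conditions: H2 (1 atm), Pd(OH)2 on carbon, THF/MeOH, rt
Reagents that add atoms: none
Why: Hydrogenolysis of the five aryl benzyl ethers under neutral conditions, which the chelated aryl ketones, the diaryl ether and the C2 stereocentres of both flavanones should survive when the reaction is stopped at full debenzylation.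

**Compound list**
1 | 2,4,6-trihydroxybenzaldehyde | O=Cc1c(O)cc(O)cc1O | starting material
2 | 2-hydroxy-4,6-bis(benzyloxy)benzaldehyde | O=Cc1c(O)cc(OCc2ccccc2)cc1OCc1ccccc1 | intermediate
3 | 1-[2-hydroxy-4,6-bis(benzyloxy)phenyl]ethan-1-one | CC(=O)c1c(O)cc(OCc2ccccc2)cc1OCc1ccccc1 | starting material
4 | potassium 3-acetyl-2,6-bis(benzyloxy)-4-hydroxyphenyl sulfate | CC(=O)c1c(O)cc(OCc2ccccc2)c(OS(=O)(=O)[O-])c1OCc1ccccc1.[K+] | intermediate
5 | 1-[3,6-dihydroxy-2,4-bis(benzyloxy)phenyl]ethan-1-one | CC(=O)c1c(O)cc(OCc2ccccc2)c(O)c1OCc1ccccc1 | intermediate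
6 | bis(4-bromophenyl)iodonium triflate | Brc1ccc([I+]c2ccc(Br)cc2)cc1.[O-]S(=O)(=O)C(F)(F)F | starting material
7 | 1-[3-(4-bromophenoxy)-6-hydroxy-2,4-bis(benzyloxy)phenyl]ethan-1-one | CC(=O)c1c(O)cc(OCc2ccccc2)c(Oc2ccc(Br)cc2)c1OCc1ccccc1 | intermediate
8 | (E)-1-[3-(4-bromophenoxy)-6-hydroxy-2,4-bis(benzyloxy)phenyl]-3-(dimethylamino)prop-2-en-1-one | CN(C)/C=C/C(=O)c1c(O)cc(OCc2ccccc2)c(Oc2ccc(Br)cc2)c1OCc1ccccc1 | intermediate
9 | 5,7-bis(benzyloxy)-6-(4-bromophenoxy)-4H-chromen-4-one | O=c1ccoc2cc(OCc3ccccc3)c(Oc3ccc(Br)cc3)c(OCc3ccccc3)c12 | intermediate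
10 | [4-(benzyloxy)phenyl]boronic acid | OB(O)c1ccc(OCc2ccccc2)cc1 | starting material
11 | (2S)-5,7-bis(benzyloxy)-2-[4-(benzyloxy)phenyl]-6-(4-bromophenoxy)chroman-4-one | O=C1C[C@@H](c2ccc(OCc3ccccc3)cc2)Oc2cc(OCc3ccccc3)c(Oc3ccc(Br)cc3)c(OCc3ccccc3)c21 | intermediate
12 | (2S)-5,7-bis(benzyloxy)-2-[4-(benzyloxy)phenyl]-6-(4-ethenylphenoxy)chroman-4-one | C=Cc1ccc(Oc2c(OCc3ccccc3)cc3c(c2OCc2ccccc2)C(=O)C[C@@H](c2ccc(OCc4ccccc4)cc2)O3)cc1 | intermediate
13 | 2-(dimethoxymethyl)-3,5-bis(benzyloxy)phenol | COC(OC)c1c(O)cc(OCc2ccccc2)cc1OCc1ccccc1 | intermediate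
14 | (6E)-3,5-bis(benzyloxy)-6-(methoxymethylidene)cyclohexa-2,4-dien-1-one (E geometry drawn for definiteness; reacts as its O-protonated ion pair) | CO/C=C1\C(OCc2ccccc2)=CC(OCc2ccccc2)=CC1=O | intermediate
15 | (2S)-5,7-bis(benzyloxy)-2-[4-(benzyloxy)phenyl]-6-{4-[(2S,4S)-5,7-bis(benzyloxy)-4-methoxychroman-2-yl]phenoxy}chroman-4-one | CO[C@H]1C[C@@H](c2ccc(Oc3c(OCc4ccccc4)cc4c(c3OCc3ccccc3)C(=O)C[C@@H](c3ccc(OCc5ccccc5)cc3)O4)cc2)Oc2cc(OCc3ccccc3)cc(OCc3ccccc3)c21 | intermediate
16 | (2S)-5,7-bis(benzyloxy)-2-[4-(benzyloxy)phenyl]-6-{4-[(2S)-5,7-bis(benzyloxy)-4-oxochroman-2-yl]phenoxy}chroman-4-one | O=C1C[C@@H](c2ccc(Oc3c(OCc4ccccc4)cc4c(c3OCc3ccccc3)C(=O)C[C@@H](c3ccc(OCc5ccccc5)cc3)O4)cc2)Oc2cc(OCc3ccccc3)cc(OCc3ccccc3)c21 | intermediate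
17 | (2S)-5,7-dihydroxy-2-(4-hydroxyphenyl)-6-{4-[(2S)-5,7-dihydroxy-4-oxochroman-2-yl]phenoxy}chroman-4-one (CNP0184214.1) | O=C1C[C@@H](c2ccc(Oc3c(O)cc4c(c3O)C(=O)C[C@@H](c3ccc(O)cc3)O4)cc2)Oc2cc(O)cc(O)c21 | target

**Step count**
Total: 9 steps. Longest linear sequence: 8 steps (3 to 17, steps 2 to 9); the aldehyde branch is 1 step.

**Steps most likely to fail**

Step 7 (proposed new method). The highly stabilised methoxycarbenium ion may be too weak an electrophile for the aryloxystyrene. The acid may instead trigger cationic oligomerisation of the styrene or Friedel–Crafts attack on the electron-rich rings. Facial discrimination of a styrene without a binding group may be poor, giving a mixture of C2 epimers of unit 1. The fallback uses known chemistry, sets out from 11 (with 3 as the source of the second chromone) and comes back at 16. Miyaura borylation of 11 (B2pin2, PdCl2(dppf), KOAc, dioxane, 80 °C) would give the pinacol boronate F1, and periodate cleavage of the pinacol ester (NaIO4, NH4OAc, acetone/H2O) the boronic acid F2. In parallel, 3 would be taken with Me2NCH(OMe)2 to the enaminone F3 and with HCl to 5,7-bis(benzyloxy)chromone F4. The conjugate addition of step 5 (Pd(OCOCF3)2, (R)-t-BuPyOx), now between F2 and F4, would then set C2 of unit 1 and give 16 directly, by-passing 12 and 15.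

Step 5. The chromone carries a 5-benzyloxy group peri to the carbonyl and three donor substituents, so insertion may be slow, protodeboronation of the electron-rich boronic acid may win, and the ee may be low. The fallback sets out from 7 and comes back at 11. Claisen–Schmidt condensation of 7 with 4-(benzyloxy)benzaldehyde (KOH, EtOH/THF) would give the chalcone F5, and NaOAc in refluxing EtOH the racemic flavanone F6. Kinetic resolution by asymmetric transfer hydrogenation (RuCl(p-cymene)[(R,R)-TsDPEN] or its antipode, HCO2H/Et3N) would reduce the (2R)-enantiomer to the cis-flavan-4-ol F7 and leave the (2S)-flavanone 11.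

Step 8. Hydride abstraction may be slow for any trans epimer, whose C4–H is poorly aligned with the arene. Alternatively the oxocarbenium ion may lose a proton, and over-oxidation to the flavone would then destroy C2 of unit 1. The fallback sets out from 15 and comes back at 16. Mild hydrolysis of the activated benzylic methyl ether (PPTS, acetone/H2O, rt) would give the flavan-4-ol F8 as a C4 epimer mixture, and Dess–Martin periodinane (NaHCO3, CH2Cl2) would oxidise it to 16.

**Further compounds**
F1 | step 7 | (2S)-5,7-bis(benzyloxy)-2-[4-(benzyloxy)phenyl]-6-[4-(4,4,5,5-tetramethyl-1,3,2-dioxaborolan-2-yl)phenoxy]chroman-4-one | CC1(C)OB(c2ccc(Oc3c(OCc4ccccc4)cc4c(c3OCc3ccccc3)C(=O)C[C@@H](c3ccc(OCc5ccccc5)cc3)O4)cc2)OC1(C)C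
F2 | step 7 | (4-{[(2S)-5,7-bis(benzyloxy)-2-[4-(benzyloxy)phenyl]-4-oxochroman-6-yl]oxy}phenyl)boronic acid | OB(O)c1ccc(Oc2c(OCc3ccccc3)cc3c(c2OCc2ccccc2)C(=O)C[C@@H](c2ccc(OCc4ccccc4)cc2)O3)cc1
F3 | step 7 | (E)-1-[2-hydroxy-4,6-bis(benzyloxy)phenyl]-3-(dimethylamino)prop-2-en-1-one | CN(C)/C=C/C(=O)c1c(O)cc(OCc2ccccc2)cc1OCc1ccccc1
F4 | step 7 | 5,7-bis(benzyloxy)-4H-chromen-4-one | O=c1ccoc2cc(OCc3ccccc3)cc(OCc3ccccc3)c12
F5 | step 5 | (E)-1-[3-(4-bromophenoxy)-6-hydroxy-2,4-bis(benzyloxy)phenyl]-3-[4-(benzyloxy)phenyl]prop-2-en-1-one | O=C(/C=C/c1ccc(OCc2ccccc2)cc1)c1c(O)cc(OCc2ccccc2)c(Oc2ccc(Br)cc2)c1OCc1ccccc1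
F6 | step 5 | racemic 5,7-bis(benzyloxy)-2-[4-(benzyloxy)phenyl]-6-(4-bromophenoxy)chroman-4-one | O=C1CC(c2ccc(OCc3ccccc3)cc2)Oc2cc(OCc3ccccc3)c(Oc3ccc(Br)cc3)c(OCc3ccccc3)c21
F7 | step 5 | (2R,4R)-5,7-bis(benzyloxy)-2-[4-(benzyloxy)phenyl]-6-(4-bromophenoxy)chroman-4-ol | O[C@@H]1C[C@H](c2ccc(OCc3ccccc3)cc2)Oc2cc(OCc3ccccc3)c(Oc3ccc(Br)cc3)c(OCc3ccccc3)c21
F8 | step 8 | (2S)-5,7-bis(benzyloxy)-2-[4-(benzyloxy)phenyl]-6-{4-[(2S)-5,7-bis(benzyloxy)-4-hydroxychroman-2-yl]phenoxy}chroman-4-one (C4 epimer mixture) | OC1C[C@@H](c2ccc(Oc3c(OCc4ccccc4)cc4c(c3OCc3ccccc3)C(=O)C[C@@H](c3ccc(OCc5ccccc5)cc3)O4)cc2)Oc2cc(OCc3ccccc3)cc(OCc3ccccc3)c21
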